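## Plan

1. Locants: the target is a cis-fused 3,7-dioxabicyclo[3.3.0]octane with ring A = C1–C5–C6(Ar)–O7–C8H2 and ring B = C1(OH)–C2(Ar)–O3–C4H2–C5(H). The retrosynthesis cuts the two phenol O–benzyl bonds, then the benzylic C6–O7 bond of ring A (C8 carried as a lactone carbonyl), then C1–C2 and C4–C5 of ring B together.
2. Enabling feature: in ring B the unit C2–O3–C4 (ArCH–O–CH2) bridges the two adjacent ring-fusion carbons C1 and C5. Ring B is therefore the [3+2] adduct of an aryl carbonyl ylide (a C–O–C dipole) and a C1=C5 double bond, and the matching dipolarophile is a ring A butenolide with C8 as the carbonyl and the C1 oxygen already in place as an enol pivalate.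
3. Forward order: ring A is made as an (S)-γ-aryl lactone and oxidised to the 3-pivaloyloxybutenolide; the ylide cycloaddition closes ring B and creates the fully substituted C1; LiAlH4 opens ring A and frees the carbinol; acid re-closes ring A as the ether; hydrogenolysis frees the phenols.
4. Stereochemistry: C6 comes from asymmetric transfer hydrogenation; C1 and C5 come from addition of the dipole anti to the C6 aryl group (the cis fusion is inherent); C2 comes from exo approach of the E-ylide; C6 is re-formed with exo aryl in the cationic closure, the absolute configuration then resting on C1 and C5.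

Key step: step 7

## Route

Step 1
Reactants: 1 4-(benzyloxy)-3,5-dimethoxybenzaldehyde; 2 methyl acrylate
Product: 3 methyl 4-[4-(benzyloxy)-3,5-dimethoxyphenyl]-4-oxobutanoate
Conditions: 3-benzyl-5-(2-hydroxyethyl)-4-methylthiazolium chloride (20 mol %), Et3N, EtOH, 80 °C
Reagents that add atoms: none
Why: Stetter reaction, in which the thiazolium-derived carbene turns the aldehyde into an acyl anion equivalent that adds 1,4 to the acrylate; no stereocentre is formed.

Step 2
Reactants: 3 methyl 4-[4-(benzyloxy)-3,5-dimethoxyphenyl]-4-oxobutanoate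
Product: 5 (5S)-5-[4-(benzyloxy)-3,5-dimethoxyphenyl]dihydrofuran-2(3H)-one, via hydroxy ester 4 (not isolated)
Conditions: RuCl[(S,S)-TsDPEN](p-cymene) (1 mol %), HCO2H/Et3N (5:2), 40 °C; then PPTS (cat.), toluene, 60 °C
Reagents that add atoms: none
Why: Noyori asymmetric transfer hydrogenation of an aryl alkyl ketone, where the (S,S)-ligand should deliver hydride through the six-membered Ru–H/N–H transition state to give the (S)-carbinol as with simple aryl alkyl ketones, followed by lactonisation that does not touch the new stereocentre.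

Step 3
Reactants: 5 (5S)-5-[4-(benzyloxy)-3,5-dimethoxyphenyl]dihydrofuran-2(3H)-one
Product: 6 (5S)-5-[4-(benzyloxy)-3,5-dimethoxyphenyl]-3-hydroxydihydrofuran-2(3H)-one (C3 epimers, used together)
Conditions: KN(SiMe3)2, THF, −78 °C; then 2-(phenylsulfonyl)-3-phenyloxaziridine, −78 °C; aq NH4Cl
Reagents that add atoms: 2-(phenylsulfonyl)-3-phenyloxaziridine, O=S(=O)(N1OC1c1ccccc1)c1ccccc1
Why: Electrophilic hydroxylation of the lactone enolate by oxygen transfer from the N-sulfonyloxaziridine; the C3 configuration is irrelevant because step 4 removes it.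

Step 4
Reactants: 6 (5S)-5-[4-(benzyloxy)-3,5-dimethoxyphenyl]-3-hydroxydihydrofuran-2(3H)-one
Product: 8 (5S)-5-[4-(benzyloxy)-3,5-dimethoxyphenyl]-3-hydroxyfuran-2(5H)-one, via keto lactone 7 (not isolated)
Conditions: DMP, CH2Cl2, 0 °C to rt; non-basic work-up, used at once
Reagents that add atoms: none
Why: Dess–Martin oxidation of the secondary alcohol gives the α-keto lactone, which should tautomerise to the conjugated enol (3-hydroxybutenolide) without involving the C5 stereocentre.

Step 5
Reactants: 8 (5S)-5-[4-(benzyloxy)-3,5-dimethoxyphenyl]-3-hydroxyfuran-2(5H)-one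
Product: 9 (5S)-5-[4-(benzyloxy)-3,5-dimethoxyphenyl]-2-oxo-2,5-dihydrofuran-3-yl 2,2-dimethylpropanoate
Conditions: pivaloyl chloride, pyridine, CH2Cl2, 0 °C
Reagents that add atoms: pivaloyl chloride, CC(C)(C)C(Cl)=O
Why: O-acylation of the acidic enol with a weak base gives a fluoride-tolerant enol ester that keeps the alkene electron-poor and is too mildly basic a medium to deprotonate the benzylic γ-position.

Step 6
Reactants: 1 4-(benzyloxy)-3,5-dimethoxybenzaldehyde; 10 (trimethylsilyl)methanol
Product: 11 2-(benzyloxy)-5-{bis[(trimethylsilyl)methoxy]methyl}-1,3-dimethoxybenzene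
Conditions: 10 (2.5 equiv), PPTS (cat.), toluene, reflux, azeotropic removal of water over 4 Å molecular sieves
Reagents that add atoms: none
Why: Acid-catalysed acetalisation driven by water removal; no stereocentre is formed.

Step 7
Reactants: 9 (5S)-5-[4-(benzyloxy)-3,5-dimethoxyphenyl]-2-oxo-2,5-dihydrofuran-3-yl 2,2-dimethylpropanoate; 11 2-(benzyloxy)-5-{bis[(trimethylsilyl)methoxy]methyl}-1,3-dimethoxybenzene
Product: 14 (1R,2R,5R,6S)-2,6-bis[4-(benzyloxy)-3,5-dimethoxyphenyl]-8-oxo-3,7-dioxabicyclo[3.3.0]octan-1-yl 2,2-dimethylpropanoate, via chloro ether 12 (not isolated), via carbonyl ylide 13 (not isolated)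
Conditions: 11 (2 equiv), AcCl (2 equiv), CH2Cl2, 0 °C to rt, evaporate; then 9 (1 equiv), CsF (4 equiv), MeCN, rt
Reagents that add atoms: none
Why: Acetyl chloride turns acetal 11 into the α-chloro ether 12, and fluoride then removes the silyl group while chloride leaves (1,3-elimination) to give the non-stabilised carbonyl ylide 13, which adds as a C–O–C dipole across the C3=C4 double bond of 9; the closest known reaction type is the silicon-based 1,3-elimination route to carbonyl ylides and their [3+2] cycloaddition to acrylate-type alkenes. Ring B is closed by a suprafacial [3+2] cycloaddition (if the bonds form one after the other, conjugate addition of the CH2 terminus followed by 5-endo-trig closure of the lactone enolate on the aryl oxocarbenium ion), so both new C–C bonds arise on one face and the ring fusion can only be cis. The two ring-fusion stereocentres C1 (from C3 of 9) and C5 (from C4 of 9) are controlled by the C6 aryl group, which shields one face of the flat butenolide so that the dipole adds anti to it. The C2 stereocentre is controlled by the ylide geometry and the approach: the aryl group sits anti to the CH2 terminus (E-ylide), and an exo approach with the ylide oxygen turned away from the lactone ring places the aryl group on the convex face, cis to the pivaloyloxy group. The step needs regioselectivity (CH2 terminus to C5, ArCH terminus to C1), secured by the lactone carbonyl, which makes C5 the electrophilic β-carbon, and by the electron-rich aryl group, which leaves the carbanion character on the CH2 terminus. It also needs π-facial selectivity, secured by the C6 aryl group, and exo selectivity, for which the substrate gives only a moderate bias and which is treated below as the main risk.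

Step 8
Reactants: 14 (1R,2R,5R,6S)-2,6-bis[4-(benzyloxy)-3,5-dimethoxyphenyl]-8-oxo-3,7-dioxabicyclo[3.3.0]octan-1-yl 2,2-dimethylpropanoate
Product: 15 (2R,3S,4R)-2-[4-(benzyloxy)-3,5-dimethoxyphenyl]-4-{(S)-[4-(benzyloxy)-3,5-dimethoxyphenyl](hydroxy)methyl}-3-(hydroxymethyl)oxolan-3-ol
Conditions: LiAlH4, THF, 0 °C to rt; aqueous NaOH work-up
Reagents that add atoms: none
Why: Hydride reduction of the lactone to the diol and of the pivalate to the free tertiary alcohol; no stereocentre is touched and the ring B ether and benzyl ethers are inert.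

Step 9
Reactants: 15 (2R,3S,4R)-2-[4-(benzyloxy)-3,5-dimethoxyphenyl]-4-{(S)-[4-(benzyloxy)-3,5-dimethoxyphenyl](hydroxy)methyl}-3-(hydroxymethyl)oxolan-3-ol
Product: 16 (1S,2R,5R,6S)-2,6-bis[4-(benzyloxy)-3,5-dimethoxyphenyl]-3,7-dioxabicyclo[3.3.0]octan-1-ol
Conditions: BF3·OEt2 (0.2 equiv), 4 Å molecular sieves, CH2Cl2, −20 °C to 0 °C
Reagents that add atoms: none
Why: Acid-mediated cyclodehydration (SN1 etherification) in which the secondary benzylic alcohol ionises and the primary hydroxyl closes ring A in the 5-exo mode, with the aryl group expected on the convex face as in related furofuran closures through benzylic cations; the ring B benzylic ether should ionise less readily because C2 is flanked by the oxygen-bearing C1, and the tertiary hydroxyl could only give an oxetane.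

Step 10
Reactants: 16 (1S,2R,5R,6S)-2,6-bis[4-(benzyloxy)-3,5-dimethoxyphenyl]-3,7-dioxabicyclo[3.3.0]octan-1-ol
Product: 17 8-hydroxysyringaresinol, (1S,2R,5R,6S)-2,6-bis(4-hydroxy-3,5-dimethoxyphenyl)-3,7-dioxabicyclo[3.3.0]octan-1-ol
Conditions: H2 (1 atm), 10% Pd/C, EtOAc, rt, stopped as soon as 16 is consumed
Reagents that add atoms: none
Why: Hydrogenolysis of the two aryl benzyl ethers, which should be cleaved well before the hindered cyclic dialkyl benzylic ethers of the bicycle; no stereocentre is touched.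

## Compound list

1 | 4-(benzyloxy)-3,5-dimethoxybenzaldehyde | O=Cc1cc(OC)c(OCc2ccccc2)c(OC)c1 | starting material
2 | methyl acrylate | C=CC(=O)OC | starting material
3 | methyl 4-[4-(benzyloxy)-3,5-dimethoxyphenyl]-4-oxobutanoate | COC(=O)CCC(=O)c1cc(OC)c(OCc2ccccc2)c(OC)c1 | intermediate
4 | methyl (4S)-4-[4-(benzyloxy)-3,5-dimethoxyphenyl]-4-hydroxybutanoate | COC(=O)CC[C@H](O)c1cc(OC)c(OCc2ccccc2)c(OC)c1 | intermediate
5 | (5S)-5-[4-(benzyloxy)-3,5-dimethoxyphenyl]dihydrofuran-2(3H)-one | COc1cc([C@H]2OC(=O)CC2)cc(OC)c1OCc1ccccc1 | intermediate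
6 | (5S)-5-[4-(benzyloxy)-3,5-dimethoxyphenyl]-3-hydroxydihydrofuran-2(3H)-one (C3 epimers) | COc1cc([C@H]2OC(=O)C(O)C2)cc(OC)c1OCc1ccccc1 | intermediate
7 | (5S)-5-[4-(benzyloxy)-3,5-dimethoxyphenyl]dihydrofuran-2,3-dione | COc1cc([C@H]2OC(=O)C(=O)C2)cc(OC)c1OCc1ccccc1 | intermediate
8 | (5S)-5-[4-(benzyloxy)-3,5-dimethoxyphenyl]-3-hydroxyfuran-2(5H)-one | COc1cc([C@H]2OC(=O)C(O)=C2)cc(OC)c1OCc1ccccc1 | intermediate
9 | (5S)-5-[4-(benzyloxy)-3,5-dimethoxyphenyl]-2-oxo-2,5-dihydrofuran-3-yl 2,2-dimethylpropanoate | COc1cc([C@H]2OC(=O)C(OC(=O)C(C)(C)C)=C2)cc(OC)c1OCc1ccccc1 | intermediate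
10 | (trimethylsilyl)methanol | C[Si](C)(C)CO | starting material
11 | 2-(benzyloxy)-5-{bis[(trimethylsilyl)methoxy]methyl}-1,3-dimethoxybenzene | COc1cc(C(OC[Si](C)(C)C)OC[Si](C)(C)C)cc(OC)c1OCc1ccccc1 | intermediate
12 | 2-(benzyloxy)-5-{chloro[(trimethylsilyl)methoxy]methyl}-1,3-dimethoxybenzene (racemic) | COc1cc(C(Cl)OC[Si](C)(C)C)cc(OC)c1OCc1ccccc1 | intermediate
13 | carbonyl ylide of aldehyde 1, ArCH=O(+)–CH2(−) with Ar = 4-(benzyloxy)-3,5-dimethoxyphenyl | [CH2-][O+]=Cc1cc(OC)c(OCc2ccccc2)c(OC)c1 | intermediate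
14 | (1R,2R,5R,6S)-2,6-bis[4-(benzyloxy)-3,5-dimethoxyphenyl]-8-oxo-3,7-dioxabicyclo[3.3.0]octan-1-yl 2,2-dimethylpropanoate | COc1cc([C@H]2OC(=O)[C@]3(OC(=O)C(C)(C)C)[C@@H](c4cc(OC)c(OCc5ccccc5)c(OC)c4)OC[C@H]23)cc(OC)c1OCc1ccccc1 | intermediate
15 | (2R,3S,4R)-2-[4-(benzyloxy)-3,5-dimethoxyphenyl]-4-{(S)-[4-(benzyloxy)-3,5-dimethoxyphenyl](hydroxy)methyl}-3-(hydroxymethyl)oxolan-3-ol | COc1cc([C@@H](O)[C@H]2CO[C@H](c3cc(OC)c(OCc4ccccc4)c(OC)c3)[C@@]2(O)CO)cc(OC)c1OCc1ccccc1 | intermediate
16 | (1S,2R,5R,6S)-2,6-bis[4-(benzyloxy)-3,5-dimethoxyphenyl]-3,7-dioxabicyclo[3.3.0]octan-1-ol | COc1cc([C@H]2OC[C@]3(O)[C@@H](c4cc(OC)c(OCc5ccccc5)c(OC)c4)OC[C@H]23)cc(OC)c1OCc1ccccc1 | intermediate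
17 | 8-hydroxysyringaresinol, (1S,2R,5R,6S)-2,6-bis(4-hydroxy-3,5-dimethoxyphenyl)-3,7-dioxabicyclo[3.3.0]octan-1-ol | COc1cc([C@H]2OC[C@]3(O)[C@@H](c4cc(OC)c(O)c(OC)c4)OC[C@H]23)cc(OC)c1O | target

## Step count and risks

Total steps: 10. Longest linear sequence: 9 steps (steps 1–5 and 7–10); step 6 is the side branch.

Steps most likely to fail:

Step 7. What may go wrong:
- low exo selectivity at C2, so that the aryl group ends on the concave face;
- slow bond formation at the acyloxy-bearing carbon, letting the ylide collapse to the aryl oxirane;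
- loss of enantiopurity through fluoride-mediated γ-deprotonation of the butenolide.

Fallback: take the oxygen off the dipolarophile and put the C1 hydroxyl in afterwards. The fallback sets out from 5 and returns at 15.
- Selenenylation of 5 (LiN(i-Pr)2, THF, −78 °C; PhSeBr) should give (5S)-5-[4-(benzyloxy)-3,5-dimethoxyphenyl]-3-(phenylselanyl)dihydrofuran-2(3H)-one F1.
- Oxidation with H2O2/pyridine in CH2Cl2 and selenoxide elimination should give the butenolide (5S)-5-[4-(benzyloxy)-3,5-dimethoxyphenyl]furan-2(5H)-one F2.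
- Cycloaddition of F2 with ylide 13, made from 11 through 12 as in step 7, should give the bicyclic lactone (1S,2S,5R,6S)-2,6-bis[4-(benzyloxy)-3,5-dimethoxyphenyl]-3,7-dioxabicyclo[3.3.0]octan-8-one F3. Here the exo aryl group lies next to a hydrogen instead of an acyloxy group.
- Hydroxylation of the bridgehead lactone enolate (KN(SiMe3)2, THF, −78 °C; 2-(phenylsulfonyl)-3-phenyloxaziridine) can only keep the cis fusion and should give the hydroxy lactone (1R,2R,5R,6S)-1-hydroxy-2,6-bis[4-(benzyloxy)-3,5-dimethoxyphenyl]-3,7-dioxabicyclo[3.3.0]octan-8-one F4.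
- LiAlH4 in THF then gives 15.

Step 9. What may go wrong: competing ionisation of the ring B benzylic ether, followed by scrambling at C2, a 1,2-shift towards the neighbouring carbinol, or capture by the benzylic hydroxyl to give an isomeric 2,5-diaryloxolane.

Fallback: keep ring A closed throughout. The fallback sets out from 14 and returns at 16.
- Reduction of 14 with i-Bu2AlH (excess) in CH2Cl2 at −78 °C should stop the lactone at the lactol and cleave the pivalate, giving the lactol (1R,2R,5R,6S)-2,6-bis[4-(benzyloxy)-3,5-dimethoxyphenyl]-3,7-dioxabicyclo[3.3.0]octane-1,8-diol F5.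
- Reduction of the cyclic oxocarbenium ion from F5 with Et3SiH and BF3·OEt2 in CH2Cl2 at −78 °C gives 16.

Step 1. What may go wrong: sluggish acyl anion formation and conjugate addition with the electron-rich aldehyde, with benzoin formation and acrylate oligomerisation taking over.

Fallback: build the keto ester by enolate alkylation. The fallback sets out from 1 and returns at 3.
- Addition of MeMgBr to 1 in THF at 0 °C should give 1-[4-(benzyloxy)-3,5-dimethoxyphenyl]ethanol F6.
- Oxidation with MnO2 in CH2Cl2 should give 1-[4-(benzyloxy)-3,5-dimethoxyphenyl]ethanone F7.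
- Alkylation of the lithium enolate of F7 (LiN(SiMe3)2, THF, −78 °C) with methyl bromoacetate gives 3.

## Further compounds

F1 | step 7 | (5S)-5-[4-(benzyloxy)-3,5-dimethoxyphenyl]-3-(phenylselanyl)dihydrofuran-2(3H)-one (C3 epimers) | COc1cc([C@H]2OC(=O)C([Se]c3ccccc3)C2)cc(OC)c1OCc1ccccc1
F2 | step 7 | (5S)-5-[4-(benzyloxy)-3,5-dimethoxyphenyl]furan-2(5H)-one | COc1cc([C@H]2OC(=O)C=C2)cc(OC)c1OCc1ccccc1
F3 | step 7 | (1S,2S,5R,6S)-2,6-bis[4-(benzyloxy)-3,5-dimethoxyphenyl]-3,7-dioxabicyclo[3.3.0]octan-8-one | COc1cc([C@H]2OC(=O)[C@@H]3[C@@H](c4cc(OC)c(OCc5ccccc5)c(OC)c4)OC[C@H]23)cc(OC)c1OCc1ccccc1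
F4 | step 7 | (1R,2R,5R,6S)-1-hydroxy-2,6-bis[4-(benzyloxy)-3,5-dimethoxyphenyl]-3,7-dioxabicyclo[3.3.0]octan-8-one | COc1cc([C@H]2OC(=O)[C@]3(O)[C@@H](c4cc(OC)c(OCc5ccccc5)c(OC)c4)OC[C@H]23)cc(OC)c1OCc1ccccc1
F5 | step 9 | (1R,2R,5R,6S)-2,6-bis[4-(benzyloxy)-3,5-dimethoxyphenyl]-3,7-dioxabicyclo[3.3.0]octane-1,8-diol (C8 epimers) | COc1cc([C@H]2OC(O)[C@]3(O)[C@@H](c4cc(OC)c(OCc5ccccc5)c(OC)c4)OC[C@H]23)cc(OC)c1OCc1ccccc1
F6 | step 1 | 1-[4-(benzyloxy)-3,5-dimethoxyphenyl]ethanol (racemic) | CC(O)c1cc(OC)c(OCc2ccccc2)c(OC)c1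
F7 | step 1 | 1-[4-(benzyloxy)-3,5-dimethoxyphenyl]ethanone | CC(=O)c1cc(OC)c(OCc2ccccc2)c(OC)c1
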